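the same everywhere: free monomer 0.83 M; initiator 26 mM

| flask | protic impurity | stray impurity | remark | time |
|---|---|---|---|---|
| north-east | 0.0083 M | 4.7 mM | run made earlier |  |
| north-west | 0.012 M | 4.7 mM | run made earlier |  |
| south-east | 0.0166 M | 2.4 mM | run made earlier |  |
| flask | 0.0166 M | 4.7 mM |  | 10 d |

- north-east (time / d: monomer in chains / %, free monomer / %): 1.25: 36.7, 63.1; 2.50: 45.1, 53.9; 4.00: 49.3, 49.8; 5.00: 51.9, 47.6; 6.00: 53.0, 45.5; 8.00: 55.9, 43.7
- north-west (time / d: monomer in chains / %, free monomer / %): 0.625: 25.9, 72.3; 1.04: 33.1, 65.3; 1.67: 39.7, 59.8; 3.00: 46.3, 52.3; 5.00: 51.3, 47.8; 8.00: 54.6, 43.3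
- south-east (time / d: monomer in chains / %, free monomer / %): 1.67: 40.8, 57.6; 3.00: 47.0, 50.8; 5.00: 51.9, 46.2; 6.00: 53.8, 44.9; 8.00: 55.8, 42.8

(each reading ± 0.3 percentage points)

- average number of monomer units in a chain (chains begun, living or dead) at 10 d
- part of the free monomer that has reacted at 10 d

- the average divides the monomer in chains by the number of chains begun, living and dead together
- the numbers in the tables scatter by 0.3 percentage points (one standard deviation)
- the earlier runs do not show the number of chains; that part of a forecast is a guess

Take the millimole per litre as your unit of count. As a rule of thumb, allow one chain per unit of initiator after each unit of stray impurity has destroyed one. What remains is the live charge N*, the initiator charge less the stray charge, 21.3 mM in the flask. I leave protic impurity out of this count: in the south-east run at 5.00 d the two columns fall short of the charge by 1.90%, close to the ratio of protic impurity to monomer, 2.00%, so I read it as taking monomer. The north-east run has the same stray charge and reads 55.9% in chains at 8.00 d. Taking that reading for the flask at 10 d and dividing it by N* gives my own guess of about 21.8 units per chain; it stays a guess, since no run shows the number of chains. The subtraction leaves a remainder only while the ratio of stray impurity to initiator stays below 1, and in the flask this ratio is 0.181.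

The forecast gives 15 units and 58.3% reacted, noting “Chains begun are not observed”. Its chain length differs from my guess.

The flask gives 21.8 units and 57.9% reacted.

    monomer in chains + living end → free monomer + living end, rate k1*[living end] as long as [monomer in chains] is above zero (k = 1.60 × 10⁻⁴ s⁻¹)
    2 living end → dead end A (k = 4.50 × 10⁻⁴ L mol⁻¹ s⁻¹)
    protic impurity + free monomer → quenched substrate (k = 6.60 × 10⁻⁴ L mol⁻¹ s⁻¹)
    free monomer + initiator → living end + monomer in chains (k = 4.90 × 10⁻⁴ L mol⁻¹ s⁻¹)
    free monomer + living end → monomer in chains + living end, rate k5*[living end]*[free monomer] (k = 5.90 × 10⁻⁴ L mol⁻¹ s⁻¹)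
    initiator + stray impurity → spent initiator B (k = 0.170 L mol⁻¹ s⁻¹)

The flask has not come to rest. From 10.0 d to 100 d, ten times as long, free monomer goes from 42.1% to 34.8% and monomer in chains from 55.9% to 63.2%, while the living end falls from 0.00122 M to 1.28 × 10⁻⁴ M. At 100 d, chains begun, two per dead end A plus the living ends, stand at 21.3 mM, the size of N*. Dividing the monomer in chains at that time by N* gives 24.6 units, and the computed values are 24.6 units and 65.2% reacted.

In the neighbour charged with 0.010 M of initiator, the ratio is 0.470, N* is 5.30 mM, and its 44.1% in chains gives 69.0 units. The computed average is 64.0, with spent initiator B at 0.00428 M, less than the stray charge of 4.7 mM.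

Readings and results were generated by integration with constants of no real substance; the scatter is artificial.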